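- If ring shrinks in proportion to the activator beside it, a pseudo-first-order decay while activator changes little, then one constant can travel from flask to flask, and I set out to get it from the earlier runs in two independent ways.

| flask | substrate | activator | remark | time |
|---|---|---|---|---|
| west | 0.10 M | 1.4 equiv | run made earlier |  |
| north-west | 0.10 M | 2.7 equiv | run made earlier |  |
| birch | 0.10 M | 2.00 equiv |  | 20 min |
| oak | 0.10 M | 4.00 equiv |  | 20 min |

| run | time / min | ring / % | substrate / % |
|---|---|---|---|
| west | 0.833 | 23 | 70 |
| west | 1.33 | 34 | 55 |
| west | 2.00 | 43 | 47 |
| west | 4.00 | 63 | 27 |
| west | 6.00 | 69 | 18 |
| west | 10.0 | 78 | 8 |
| north-west | 1.50 | 53 | 31 |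
| north-west | 3.00 | 75 | 11 |
| north-west | 5.00 | 76 | 5 |
| north-west | 6.00 | 77 | 1 |
| north-west | 8.00 | 73 | 3 |
| north-west | 10.0 | 67 | 1 |

(each reading ± 1.5 percentage points)

- the analysis behind the earlier runs scatters by 1.5 percentage points, standard deviation

* which of the two there is more of at the end, birch (over-reaction product / ring)
* which of the two there is more of at the end, oak (over-reaction product / ring)
* ring at the end, in percent of the substrate charged, birch
* ring at the end, in percent of the substrate charged, oak

- In north-west, ring fell from 77% at 6.00 min to 67% at 10.0 min. At 8.00 min I reckoned 0.149 M of activator: the charge, less the substrate gone, less one more for each part missing from the balance. That gave 0.233 /M/min, the ring-wear constant, which is the fraction of ring lost per minute for each mole per litre of activator.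
- In west, the missing part grew by 4 percentage points between 4.00 min and 10.0 min. With ring and activator taken at 6.00 min, this gave 0.215 /M/min.
- The two readings parted a little, west being lower, but west's gain of 4 points is built from several readings and carries a combined scatter of 3 points, so I kept the north-west figure.
- I took the wear to start from north-west's 76% of ring at 5.00 min, stretched inversely with activator: 6.75 min in birch and 3.38 min in oak. I reckoned activator at that point at 0.0810 M in birch and 0.281 M in oak.
- The first round gave 59.2% of ring in birch and 25.5% in oak. Putting the activator spent on that lost ring back in, at its mean, gave 60.7% and 28.2%.
- Reading the rest as over-reaction product, I expected more ring than over-reaction product in birch. In oak I expected less ring than over-reaction product.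
- The forecast said ring in birch at 60% (51% to 68%) and over-reaction product in oak, with ring at 30% (16% to 42%), and warned: “The order in activator for over-reaction is poorly fixed”.
- The flasks gave 64.0% of ring against 29.5% of over-reaction product in birch, and 29.3% against 65.0% in oak, so the forecast held on each count. In birch, the step from substrate and activator to activated form had half of its turnover behind it by 1.19 min, and at 10.0 min ring stood at 75.1% with 2.09% of substrate left. At 20.0 min in birch, ring was being made more slowly than it was used up, the ratio of the two rates being 0.0342. The ring-wear constant, run from 10.0 min with the mean activator of that stretch, gives 62.1% against the 64.0% found.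

    substrate + activator → activated form (k = 0.0550 /M/s)
    activated form → ring (k = 0.0830 /s)
    substrate + activated form → open dimer (k = 0.0630 /M/s)
    activator + ring → over-reaction product (k = 0.00390 /M/s)

- On a neighbour of birch charged with 0.060 M of substrate, the same reckoning starts the wear at 11.2 min with 0.0486 M of activator, and gives 68.8% of ring, then 69.1% on the second round. That computed neighbour holds 74.9% of ring.

Readings and results come from a simulation for an exercise; noise was put on by code.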